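**Plan**

1. Cuts: the seven O‑benzyl bonds; in the lower unit C3–O and C4–H (hydroboration of a 4‑aryl‑2H‑chromene) and the lower C4–upper C6 bond (Suzuki–Miyaura); in the upper unit C4–H (ketone reduction), C6–Br, and last the O1–C8a and C4a–C4 bonds together.
2. Enabling feature: in ring A of the upper unit the ether oxygen O1 sits on C8a and the carbinol carbon C4 on the neighbouring C4a. With C4 at the ketone level, an arene lithiated at C4a and fluorinated at C8a is a 1,2‑dipole that can take up the whole O1–C2–C3–C4 chain.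
3. Key event: the chain comes in as a trans‑β‑lactone, a four‑membered ring whose O1–C4 bond is not in the target and is made only to lock C2 and C3. The aryllithium breaks this bond by acyl attack and the freed alkoxide O1 displaces fluoride at C8a, so the oxetanone is expanded to ring C of the upper unit.
4. Forward order: β‑lactone and bromofluoroarene → upper ring C (step 7) → C4 reduction → C6 bromination; separately, lower rings A and C as a (2R)‑flavanone enol triflate; then coupling, hydroboration, debenzylation.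
5. Stereochemistry: upper C2/C3 from a catalytic asymmetric anti‑glycolate Mukaiyama aldol, carried through the lactone with retention; upper C4 from substrate‑controlled hydride delivery; lower C2 from catalytic asymmetric conjugate addition; lower C3/C4 from hydroboration anti to the 2‑aryl group.

Key step: step 7

Remark: the SMILES is read as upper unit (2R,3S,4R) and lower unit (2S,3R,4S), both 2,3‑trans‑3,4‑trans; flavan numbering is used for both units.

**Step 1**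
Reactants: 1 3‑fluorobenzene‑1,2‑diol
Product: 2 1,2‑bis(benzyloxy)‑3‑fluorobenzene
Conditions: BnBr (2.2 equiv), K2CO3, DMF, 60 °C
Reagents that add atoms: benzyl bromide, BrCc1ccccc1
Why: Williamson ether synthesis alkylates both phenoxides with benzyl bromide, and no stereocenter is involved.

**Step 2**
Reactants: 2 1,2‑bis(benzyloxy)‑3‑fluorobenzene
Product: 3 1,2‑bis(benzyloxy)‑4‑bromo‑3‑fluorobenzene
Conditions: NBS (1.05 equiv), MeCN, 0 °C to rt
Reagents that add atoms: N‑bromosuccinimide, O=C1CCC(=O)N1Br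
Why: Electrophilic aromatic bromination should go para to the unhindered 1‑benzyloxy group (C4, ortho to fluorine), because the doubly flanked 2‑benzyloxy group is twisted out of conjugation and the position para to it is meta to fluorine.

**Step 3**
Reactants: 4 (benzyloxy)acetyl chloride
Product: 5 S‑ethyl 2‑(benzyloxy)ethanethioate
Conditions: EtSH, pyridine, CH2Cl2, 0 °C
Reagents that add atoms: ethanethiol, CCS
Why: Acyl substitution of the acid chloride by the thiol (thioesterification), with pyridine as acid scavenger.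

**Step 4**
Reactants: 5 S‑ethyl 2‑(benzyloxy)ethanethioate
Product: 6 (Z)‑{[2‑(benzyloxy)‑1‑(ethylsulfanyl)ethenyl]oxy}trimethylsilane
Conditions: LiN(iPr)2, THF, −78 °C; then Me3SiCl
Reagents that add atoms: chlorotrimethylsilane, C[Si](C)(C)Cl
Why: Kinetic enolization of the thioester and O‑silylation give the ketene silyl thioacetal for the Mukaiyama aldol, taken on as the (Z) isomer.

**Step 5**
Reactants: 6 (Z)‑{[2‑(benzyloxy)‑1‑(ethylsulfanyl)ethenyl]oxy}trimethylsilane; 7 4‑(benzyloxy)benzaldehyde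
Product: 8 S‑ethyl (2R,3R)‑2‑(benzyloxy)‑3‑[4‑(benzyloxy)phenyl]‑3‑hydroxypropanethioate
Conditions: Sn(OTf)2 (20 mol %), (S)‑1‑ethyl‑2‑(piperidin‑1‑ylmethyl)pyrrolidine (22 mol %), EtCN, −78 °C, slow addition; then 1 M HCl, THF
Reagents that add atoms: none
Why: Mukaiyama aldol under a chiral Lewis acid of divalent tin and the (S)‑proline‑derived diamine, a combination known to give anti 2‑benzyloxy‑3‑hydroxy thioesters from this enol silane; attack on the si face of the aldehyde should set C3 as R, the anti topology sets C2 as R, and the silyl ether is cleaved on acidic work‑up.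

**Step 6**
Reactants: 8 S‑ethyl (2R,3R)‑2‑(benzyloxy)‑3‑[4‑(benzyloxy)phenyl]‑3‑hydroxypropanethioate
Product: 9 (3R,4R)‑3‑(benzyloxy)‑4‑[4‑(benzyloxy)phenyl]oxetan‑2‑one
Conditions: Hg(OCOCF3)2 (1.1 equiv), Na2HPO4, MeCN, 0 °C; used at once
Reagents that add atoms: none
Why: Thiophilic activation of the thioester by divalent mercury lets the β‑hydroxyl close the four‑membered lactone (carboxyl‑activation lactonization) with retention at both carbons, so the anti aldol should give the trans lactone, and the buffer guards its acid‑labile benzylic C–O bond.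

**Step 7**
Reactants: 3 1,2‑bis(benzyloxy)‑4‑bromo‑3‑fluorobenzene; 9 (3R,4R)‑3‑(benzyloxy)‑4‑[4‑(benzyloxy)phenyl]oxetan‑2‑one
Product: 12 (2R,3R)‑3,7,8‑tris(benzyloxy)‑2‑[4‑(benzyloxy)phenyl]‑2,3‑dihydro‑4H‑chromen‑4‑one, via aryllithium 10 (not isolated), via lithium aldolate 11 (not isolated)
Conditions: n‑BuLi (1.05 equiv), THF, −78 °C; cannulate into 9 (1.2 equiv), THF, −78 °C; then DMPU, −78 to 0 °C
Reagents that add atoms: none
Why: Proposed new method: bromine–lithium exchange gives the ortho‑fluoro aryllithium 10, which attacks the strained acyl carbon of 9; collapse of the four‑membered tetrahedral intermediate breaks the acyl C–O bond and frees the benzylic alkoxide as aldolate 11, whose oxygen then displaces the fluoride, now ortho to the new aryl ketone, by addition–elimination (6‑exo‑trig closure through an anionic σ‑adduct, LiF as driving force), so that the two neighbouring arene carbons are formally inserted into the lactone acyl C–O bond. The closest known reaction types are the acyl opening of β‑lactones by organolithium reagents to β‑hydroxy ketones and the base‑mediated closure of ortho‑fluoroaryl ketones onto a pendant oxygen nucleophile to chromanones, chromones and xanthones; their merger in one flask on a β‑lactone is the new element. No stereocenter is formed: C2 and C3 come from 9 with retention because no bond at either carbon is touched, and the 2,3‑trans product is also the more stable epimer. Regiochemistry is fixed by the substrate, the C–C bond forming at the former C–Br carbon and the C–O bond at the C–F carbon. The step needs acyl attack to beat α‑deprotonation of 9 and a second addition to the ketone, and ring closure to beat retro‑aldol cleavage or dehydration of 11; low temperature, inverse addition to a slight excess of 9, the chelated lithium aldolate and fluoride as the best leaving group next to a carbonyl should secure this.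

**Step 8**
Reactants: 12 (2R,3R)‑3,7,8‑tris(benzyloxy)‑2‑[4‑(benzyloxy)phenyl]‑2,3‑dihydro‑4H‑chromen‑4‑one
Product: 13 (2R,3S,4R)‑3,7,8‑tris(benzyloxy)‑2‑[4‑(benzyloxy)phenyl]‑3,4‑dihydro‑2H‑chromen‑4‑ol
Conditions: NaBH4, THF/MeOH, −20 to 0 °C
Reagents that add atoms: none
Why: Hydride reduction of the 2,3‑trans 3‑alkoxychromanone by axial attack on the half‑chair should give the equatorial 4‑hydroxyl trans to the 3‑benzyloxy group, as known for borohydride reduction of 2,3‑trans dihydroflavonols.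

**Step 9**
Reactants: 13 (2R,3S,4R)‑3,7,8‑tris(benzyloxy)‑2‑[4‑(benzyloxy)phenyl]‑3,4‑dihydro‑2H‑chromen‑4‑ol
Product: 14 (2R,3S,4R)‑3,7,8‑tris(benzyloxy)‑2‑[4‑(benzyloxy)phenyl]‑6‑bromo‑3,4‑dihydro‑2H‑chromen‑4‑ol
Conditions: NBS (1.0 equiv), CH2Cl2, −20 °C
Reagents that add atoms: N‑bromosuccinimide, O=C1CCC(=O)N1Br
Why: Electrophilic aromatic bromination should occur at C6, para to the ring oxygen O1 and ortho to the 7‑benzyloxy group, the most electron‑rich C–H position of the molecule.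

**Step 10**
Reactants: 15 1‑(2,3,4‑trihydroxyphenyl)ethan‑1‑one
Product: 16 1‑[3,4‑bis(benzyloxy)‑2‑hydroxyphenyl]ethan‑1‑one
Conditions: BnBr (2.1 equiv), K2CO3, acetone, reflux
Reagents that add atoms: benzyl bromide, BrCc1ccccc1
Why: Williamson etherification of the 3‑ and 4‑hydroxyls, the 2‑hydroxyl staying free because it is tied in a hydrogen bond to the ketone.

**Step 11**
Reactants: 16 1‑[3,4‑bis(benzyloxy)‑2‑hydroxyphenyl]ethan‑1‑one
Product: 18 7,8‑bis(benzyloxy)‑4H‑chromen‑4‑one, via enaminone 17 (not isolated)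
Conditions: Me2NCH(OMe)2, toluene, 100 °C; then conc. HCl, CH2Cl2, rt
Reagents that add atoms: N,N‑dimethylformamide dimethyl acetal, COC(OC)N(C)C
Why: Condensation of the methyl ketone with the amide acetal gives the enaminone, and acid closes the pyranone by conjugate attack of the phenol and loss of dimethylamine (enaminone chromone synthesis).

**Step 12**
Reactants: 18 7,8‑bis(benzyloxy)‑4H‑chromen‑4‑one; 19 [4‑(benzyloxy)phenyl]boronic acid
Product: 20 (2R)‑7,8‑bis(benzyloxy)‑2‑[4‑(benzyloxy)phenyl]‑2,3‑dihydro‑4H‑chromen‑4‑one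
Conditions: Pd(OCOCF3)2 (5 mol %), (S)‑4‑tert‑butyl‑2‑(pyridin‑2‑yl)‑4,5‑dihydro‑1,3‑oxazole (6 mol %), NH4PF6 (30 mol %), H2O (5 equiv), ClCH2CH2Cl, 60 °C
Reagents that add atoms: none
Why: Asymmetric conjugate addition of an arylboronic acid to a chromone under a cationic pyridine‑oxazoline complex of divalent palladium, in which the (S)‑ligand should direct the aryl group to the face that gives the (2R)‑flavanone, and the base‑free conditions avoid ring opening.

**Step 13**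
Reactants: 20 (2R)‑7,8‑bis(benzyloxy)‑2‑[4‑(benzyloxy)phenyl]‑2,3‑dihydro‑4H‑chromen‑4‑one
Product: 21 (2R)‑7,8‑bis(benzyloxy)‑2‑[4‑(benzyloxy)phenyl]‑2H‑chromen‑4‑yl trifluoromethanesulfonate
Conditions: Tf2O, 2,6‑di‑tert‑butyl‑4‑methylpyridine, CH2Cl2, 0 °C to rt, dark
Reagents that add atoms: trifluoromethanesulfonic anhydride, O=S(=O)(OS(=O)(=O)C(F)(F)F)C(F)(F)F
Why: Enol triflate formation by O‑triflation of the ketone with a hindered pyridine base avoids a free enolate that could open the pyranone, so C2 stays untouched.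

**Step 14**
Reactants: 14 (2R,3S,4R)‑3,7,8‑tris(benzyloxy)‑2‑[4‑(benzyloxy)phenyl]‑6‑bromo‑3,4‑dihydro‑2H‑chromen‑4‑ol; 21 (2R)‑7,8‑bis(benzyloxy)‑2‑[4‑(benzyloxy)phenyl]‑2H‑chromen‑4‑yl trifluoromethanesulfonate
Product: 23 (2R,3S,4R)‑3,7,8‑tris(benzyloxy)‑2‑[4‑(benzyloxy)phenyl]‑6‑{(2R)‑7,8‑bis(benzyloxy)‑2‑[4‑(benzyloxy)phenyl]‑2H‑chromen‑4‑yl}‑3,4‑dihydro‑2H‑chromen‑4‑ol, via arylboronate 22 (not isolated)
Conditions: B2pin2, PdCl2(dppf) (5 mol %), KOAc, 1,4‑dioxane, 80 °C; then 21, aq. K3PO4, 40 °C, dark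
Reagents that add atoms: none
Why: Miyaura borylation of the aryl bromide and Suzuki–Miyaura coupling of the arylboronate with the enol triflate in the same flask join upper C6 to lower C4 at positions fixed by the two leaving groups; the reactive enol triflate allows a coupling temperature low enough to keep the 2‑aryl‑2H‑chromene from racemizing by reversible electrocyclic ring opening, and no stereocenter is touched.

**Step 15**
Reactants: 23 (the 4‑aryl‑2H‑chromene of step 14)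
Product: 24 (2R,3S,4R)‑3,7,8‑tris(benzyloxy)‑2‑[4‑(benzyloxy)phenyl]‑6‑{(2S,3R)‑7,8‑bis(benzyloxy)‑2‑[4‑(benzyloxy)phenyl]‑3‑hydroxy‑3,4‑dihydro‑2H‑chromen‑4‑yl}‑3,4‑dihydro‑2H‑chromen‑4‑ol, lower C4–aryl bond trans to the 3‑hydroxyl and cis to the 2‑aryl group (hepta‑O‑benzyl ether of the target)
Conditions: BH3·THF (5 equiv), THF, 0 °C to rt, dark; then NaOH, H2O2, H2O, 0 °C
Reagents that add atoms: hydrogen peroxide, OO
Why: Hydroboration–oxidation of the trisubstituted styrene‑type double bond should place boron on C3 and hydrogen on the diaryl‑substituted C4, syn and from the face opposite to the 2‑aryl group, so the 3‑hydroxyl ends up trans to both the 2‑aryl and the 4‑aryl group, as in the hydroboration of flav‑3‑enes to 2,3‑trans flavan‑3‑ols.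

**Step 16**
Reactants: 24 (hepta‑O‑benzyl ether of the target)
Product: 25 target
Conditions: H2 (1 atm), Pd(OH)2/C, THF/MeOH, rt, argon work‑up
Reagents that add atoms: none
Why: Hydrogenolysis of the seven benzyl ethers under neutral conditions should leave the secondary benzylic 4‑hydroxyl and the cyclic benzylic ether bonds intact, as in the debenzylation of other para‑oxygenated benzylic carbinols and of flavan‑3‑ol benzyl ethers.

**Compound list**

1 | 3‑fluorobenzene‑1,2‑diol | Oc1cccc(F)c1O | starting material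
2 | 1,2‑bis(benzyloxy)‑3‑fluorobenzene | Fc1cccc(OCc2ccccc2)c1OCc1ccccc1 | intermediate
3 | 1,2‑bis(benzyloxy)‑4‑bromo‑3‑fluorobenzene | Fc1c(Br)ccc(OCc2ccccc2)c1OCc1ccccc1 | intermediate
4 | (benzyloxy)acetyl chloride | ClC(=O)COCc1ccccc1 | starting material
5 | S‑ethyl 2‑(benzyloxy)ethanethioate | CCSC(=O)COCc1ccccc1 | intermediate
6 | (Z)‑{[2‑(benzyloxy)‑1‑(ethylsulfanyl)ethenyl]oxy}trimethylsilane | CCS/C(O[Si](C)(C)C)=C\OCc1ccccc1 | intermediate
7 | 4‑(benzyloxy)benzaldehyde | O=Cc1ccc(OCc2ccccc2)cc1 | starting material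
8 | S‑ethyl (2R,3R)‑2‑(benzyloxy)‑3‑[4‑(benzyloxy)phenyl]‑3‑hydroxypropanethioate (anti) | CCSC(=O)[C@H](OCc1ccccc1)[C@H](O)c1ccc(OCc2ccccc2)cc1 | intermediate
9 | (3R,4R)‑3‑(benzyloxy)‑4‑[4‑(benzyloxy)phenyl]oxetan‑2‑one (trans) | O=C1O[C@H](c2ccc(OCc3ccccc3)cc2)[C@H]1OCc1ccccc1 | intermediate
10 | [3,4‑bis(benzyloxy)‑2‑fluorophenyl]lithium | [Li]c1ccc(OCc2ccccc2)c(OCc2ccccc2)c1F | intermediate (not isolated)
11 | lithium alkoxide of (2R,3R)‑1‑[3,4‑bis(benzyloxy)‑2‑fluorophenyl]‑2‑(benzyloxy)‑3‑[4‑(benzyloxy)phenyl]‑3‑hydroxypropan‑1‑one | [Li]O[C@H](c1ccc(OCc2ccccc2)cc1)[C@@H](OCc1ccccc1)C(=O)c1ccc(OCc2ccccc2)c(OCc2ccccc2)c1F | intermediate (not isolated)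
12 | (2R,3R)‑3,7,8‑tris(benzyloxy)‑2‑[4‑(benzyloxy)phenyl]‑2,3‑dihydro‑4H‑chromen‑4‑one (2,3‑trans) | O=C1c2ccc(OCc3ccccc3)c(OCc3ccccc3)c2O[C@H](c2ccc(OCc3ccccc3)cc2)[C@H]1OCc1ccccc1 | intermediate
13 | (2R,3S,4R)‑3,7,8‑tris(benzyloxy)‑2‑[4‑(benzyloxy)phenyl]‑3,4‑dihydro‑2H‑chromen‑4‑ol (2,3‑trans‑3,4‑trans) | O[C@@H]1c2ccc(OCc3ccccc3)c(OCc3ccccc3)c2O[C@H](c2ccc(OCc3ccccc3)cc2)[C@H]1OCc1ccccc1 | intermediate
14 | (2R,3S,4R)‑3,7,8‑tris(benzyloxy)‑2‑[4‑(benzyloxy)phenyl]‑6‑bromo‑3,4‑dihydro‑2H‑chromen‑4‑ol | O[C@@H]1c2cc(Br)c(OCc3ccccc3)c(OCc3ccccc3)c2O[C@H](c2ccc(OCc3ccccc3)cc2)[C@H]1OCc1ccccc1 | intermediate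
15 | 1‑(2,3,4‑trihydroxyphenyl)ethan‑1‑one | CC(=O)c1ccc(O)c(O)c1O | starting material
16 | 1‑[3,4‑bis(benzyloxy)‑2‑hydroxyphenyl]ethan‑1‑one | CC(=O)c1ccc(OCc2ccccc2)c(OCc2ccccc2)c1O | intermediate
17 | (E)‑1‑[3,4‑bis(benzyloxy)‑2‑hydroxyphenyl]‑3‑(dimethylamino)prop‑2‑en‑1‑one | CN(C)/C=C/C(=O)c1ccc(OCc2ccccc2)c(OCc2ccccc2)c1O | intermediate (not isolated)
18 | 7,8‑bis(benzyloxy)‑4H‑chromen‑4‑one | O=c1ccoc2c(OCc3ccccc3)c(OCc3ccccc3)ccc12 | intermediate
19 | [4‑(benzyloxy)phenyl]boronic acid | OB(O)c1ccc(OCc2ccccc2)cc1 | starting material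
20 | (2R)‑7,8‑bis(benzyloxy)‑2‑[4‑(benzyloxy)phenyl]‑2,3‑dihydro‑4H‑chromen‑4‑one | O=C1C[C@H](c2ccc(OCc3ccccc3)cc2)Oc2c(OCc3ccccc3)c(OCc3ccccc3)ccc12 | intermediate
21 | (2R)‑7,8‑bis(benzyloxy)‑2‑[4‑(benzyloxy)phenyl]‑2H‑chromen‑4‑yl trifluoromethanesulfonate | O=S(=O)(OC1=C[C@H](c2ccc(OCc3ccccc3)cc2)Oc2c(OCc3ccccc3)c(OCc3ccccc3)ccc12)C(F)(F)F | intermediate
22 | (2R,3S,4R)‑3,7,8‑tris(benzyloxy)‑2‑[4‑(benzyloxy)phenyl]‑6‑(4,4,5,5‑tetramethyl‑1,3,2‑dioxaborolan‑2‑yl)‑3,4‑dihydro‑2H‑chromen‑4‑ol | O[C@@H]1c2cc(B3OC(C)(C)C(C)(C)O3)c(OCc3ccccc3)c(OCc3ccccc3)c2O[C@H](c2ccc(OCc3ccccc3)cc2)[C@H]1OCc1ccccc1 | intermediate (not isolated)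
23 | (2R,3S,4R)‑3,7,8‑tris(benzyloxy)‑2‑[4‑(benzyloxy)phenyl]‑6‑{(2R)‑7,8‑bis(benzyloxy)‑2‑[4‑(benzyloxy)phenyl]‑2H‑chromen‑4‑yl}‑3,4‑dihydro‑2H‑chromen‑4‑ol | O[C@@H]1c2cc(C3=C[C@H](c4ccc(OCc5ccccc5)cc4)Oc4c(OCc5ccccc5)c(OCc5ccccc5)ccc34)c(OCc3ccccc3)c(OCc3ccccc3)c2O[C@H](c2ccc(OCc3ccccc3)cc2)[C@H]1OCc1ccccc1 | intermediate
24 | hepta‑O‑benzyl ether of the target: upper unit (2R,3S,4R) with 3‑, 7‑, 8‑ and 4'‑O‑benzyl and free 4‑OH; lower unit (2S,3R) with 7‑, 8‑ and 4'‑O‑benzyl, free 3‑OH and the C4–aryl bond trans to 3‑OH, all six centres with the geometry of the target | O[C@@H]1c2cc([C@H]3c4ccc(OCc5ccccc5)c(OCc5ccccc5)c4O[C@@H](c4ccc(OCc5ccccc5)cc4)[C@@H]3O)c(OCc3ccccc3)c(OCc3ccccc3)c2O[C@H](c2ccc(OCc3ccccc3)cc2)[C@H]1OCc1ccccc1 | intermediate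
25 | (2R,3S,4R)‑2‑(4‑hydroxyphenyl)‑6‑[(2S,3R,4S)‑3,7,8‑trihydroxy‑2‑(4‑hydroxyphenyl)‑3,4‑dihydro‑2H‑chromen‑4‑yl]‑3,4‑dihydro‑2H‑chromene‑3,4,7,8‑tetrol | Oc1ccc([C@H]2Oc3c(cc([C@H]4c5ccc(O)c(O)c5O[C@@H](c5ccc(O)cc5)[C@@H]4O)c(O)c3O)[C@@H](O)[C@@H]2O)cc1 | target

**Step count and risks**

Total: 16 steps. Longest linear sequence: 10 steps (steps 3, 4, 5, 6, 7, 8, 9, 14, 15, 16, from 4).

Steps most likely to fail:

1. Step 7 (proposed new method). The aryllithium may deprotonate the lactone at C3 or add twice; the lactone may lose CO2; the lithium aldolate may undergo retro‑aldol cleavage or dehydration faster than fluoride displacement, which would erode the configuration at C2 and C3. The fallback sets out from chromone 18 and boronic acid 19 and comes back at 12. Conjugate addition as in step 12 but with the (R)‑enantiomer of the ligand should give (2S)‑7,8‑bis(benzyloxy)‑2‑[4‑(benzyloxy)phenyl]‑2,3‑dihydro‑4H‑chromen‑4‑one F1. tBuMe2SiOTf/Et3N should convert it into the silyl enol ether F2. Rubottom oxidation with dimethyldioxirane anti to the 2‑aryl group, then HF·pyridine, should give the trans (2R,3R)‑3‑hydroxyflavanone F3. Benzylation with BnBr/Ag2O then gives 12.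

2. Step 14. The electron‑rich arylboronate may protodeboronate, the free carbinol may interfere with the catalyst, or the chromene may lose enantiopurity at C2 by thermal or photochemical ring opening during a sluggish coupling. The fallback sets out from 14 and flavanone 20 and comes back at 23. tBuMe2SiCl/imidazole should give the 4‑O‑silyl ether of the bromide F4. Bromine–lithium exchange (n‑BuLi, −78 °C), transmetalation with CeCl3 and 1,2‑addition to 20 should give the tertiary benzylic alcohol F5 as a mixture of C4 epimers. Dehydration with MsCl/Et3N should give the silyl ether of the 4‑aryl‑2H‑chromene F6, and Bu4NF then frees 23.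

3. Step 16. Once the 7‑hydroxyl is freed, the upper benzylic 4‑hydroxyl may ionize and be hydrogenolysed to the flavan‑3‑ol. The fallback sets out from 24 and comes back at 25. Selective oxidation of the benzylic carbinol with MnO2 (the lower, non‑benzylic 3‑hydroxyl should stay) gives the hepta‑O‑benzyl upper‑unit ketone F7. Hydrogenolysis (H2, Pd(OH)2/C) gives the free‑phenolic dihydroflavonol dimer F8. NaBH4 reduction, which is known to give 2,3‑trans‑3,4‑trans diols from free‑phenolic 2,3‑trans dihydroflavonols, then gives 25.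

**Further compounds**

F1 | step 7 | (2S)‑7,8‑bis(benzyloxy)‑2‑[4‑(benzyloxy)phenyl]‑2,3‑dihydro‑4H‑chromen‑4‑one | O=C1C[C@@H](c2ccc(OCc3ccccc3)cc2)Oc2c(OCc3ccccc3)c(OCc3ccccc3)ccc12
F2 | step 7 | tert‑butyl({(2S)‑7,8‑bis(benzyloxy)‑2‑[4‑(benzyloxy)phenyl]‑2H‑chromen‑4‑yl}oxy)dimethylsilane | CC(C)(C)[Si](C)(C)OC1=C[C@@H](c2ccc(OCc3ccccc3)cc2)Oc2c(OCc3ccccc3)c(OCc3ccccc3)ccc12
F3 | step 7 | (2R,3R)‑7,8‑bis(benzyloxy)‑2‑[4‑(benzyloxy)phenyl]‑3‑hydroxy‑2,3‑dihydro‑4H‑chromen‑4‑one | O=C1c2ccc(OCc3ccccc3)c(OCc3ccccc3)c2O[C@H](c2ccc(OCc3ccccc3)cc2)[C@H]1O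
F4 | step 14 | tert‑butyl{[(2R,3R,4R)‑3,7,8‑tris(benzyloxy)‑2‑[4‑(benzyloxy)phenyl]‑6‑bromo‑3,4‑dihydro‑2H‑chromen‑4‑yl]oxy}dimethylsilane | CC(C)(C)[Si](C)(C)O[C@@H]1c2cc(Br)c(OCc3ccccc3)c(OCc3ccccc3)c2O[C@H](c2ccc(OCc3ccccc3)cc2)[C@H]1OCc1ccccc1
F5 | step 14 | (2R)‑7,8‑bis(benzyloxy)‑2‑[4‑(benzyloxy)phenyl]‑4‑{(2R,3R,4R)‑3,7,8‑tris(benzyloxy)‑2‑[4‑(benzyloxy)phenyl]‑4‑[(tert‑butyldimethylsilyl)oxy]‑3,4‑dihydro‑2H‑chromen‑6‑yl}‑3,4‑dihydro‑2H‑chromen‑4‑ol (C4 epimers) | CC(C)(C)[Si](C)(C)O[C@@H]1c2cc(C3(O)C[C@H](c4ccc(OCc5ccccc5)cc4)Oc4c(OCc5ccccc5)c(OCc5ccccc5)ccc34)c(OCc3ccccc3)c(OCc3ccccc3)c2O[C@H](c2ccc(OCc3ccccc3)cc2)[C@H]1OCc1ccccc1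
F6 | step 14 | 4‑O‑(tert‑butyldimethylsilyl) ether of 23 | CC(C)(C)[Si](C)(C)O[C@@H]1c2cc(C3=C[C@H](c4ccc(OCc5ccccc5)cc4)Oc4c(OCc5ccccc5)c(OCc5ccccc5)ccc34)c(OCc3ccccc3)c(OCc3ccccc3)c2O[C@H](c2ccc(OCc3ccccc3)cc2)[C@H]1OCc1ccccc1
F7 | step 16 | upper‑unit 4‑ketone of 24: (2R,3R)‑3,7,8‑tris(benzyloxy)‑2‑[4‑(benzyloxy)phenyl]‑6‑{(2S,3R)‑7,8‑bis(benzyloxy)‑2‑[4‑(benzyloxy)phenyl]‑3‑hydroxy‑3,4‑dihydro‑2H‑chromen‑4‑yl}‑2,3‑dihydro‑4H‑chromen‑4‑one, lower C4 as in the target | O=C1c2cc([C@H]3c4ccc(OCc5ccccc5)c(OCc5ccccc5)c4O[C@@H](c4ccc(OCc5ccccc5)cc4)[C@@H]3O)c(OCc3ccccc3)c(OCc3ccccc3)c2O[C@H](c2ccc(OCc3ccccc3)cc2)[C@H]1OCc1ccccc1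
F8 | step 16 | free‑phenolic dihydroflavonol dimer: (2R,3R)‑3,7,8‑trihydroxy‑2‑(4‑hydroxyphenyl)‑6‑[(2S,3R)‑3,7,8‑trihydroxy‑2‑(4‑hydroxyphenyl)‑3,4‑dihydro‑2H‑chromen‑4‑yl]‑2,3‑dihydro‑4H‑chromen‑4‑one, lower C4 as in the target | O=C1c2cc([C@H]3c4ccc(O)c(O)c4O[C@@H](c4ccc(O)cc4)[C@@H]3O)c(O)c(O)c2O[C@H](c2ccc(O)cc2)[C@H]1O
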